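**Strategy.** Penibenzophenone C is read as a ring-opened anthraquinone. The ester carbon of ring A and a phenolic oxygen of ring B flank the central ketone, and reconnecting them restores the C10–C4a bond of a 1,6,8-trioxygenated 3-methylanthraquinone (questin; C9 lies between O1 and O8, C10 is the future ester carbon). One Baeyer–Villiger oxygen insertion into C10–C4a thus sets up the crowded ketone, the ester carbon and two distinguishable ring-B oxygens (lactone oxygen versus benzyl ether) together. The substrate is questin benzylated on O1, which screens C9, and pivaloylated on O6, which makes ring A the poorer migrating group and falls off when methoxide opens the lactone.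

Key step: step 9

**Remarks on the chemistry**
- Anthraquinone numbering of questin is used throughout. Ring A is the methoxy/ester ring and ring B the methyl-bearing ring.
- The two ring-B oxygens of the target are equivalent by the local symmetry of that ring, so either may carry the acetyl group.
- The ring-A diene must be the 1,1-dimethoxy-3-silyloxy isomer. Only this one leaves OMe at the peri position C8 and OH at C6; a 1,3-dimethoxy-1-silyloxy diene would give the reverse pattern.
- 4,4-Dimethoxybut-3-en-2-one is assumed not to be a routine catalogue item and is made in two steps.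
- The O6 ester is a pivalate because it should survive the carbonate benzylation of step 8 and perhydrolysis in step 9, while withdrawing electrons like any acyloxy group.
- Cycloadducts 5 and 15 are racemic; one enantiomer is drawn.

**Step 1**
Reactants: 1 methyl 3-methylbut-2-enoate
Product: 3 1-methoxy-3-methyl-1-(trimethylsilyloxy)buta-1,3-diene, via lithium dienolate 2 (not isolated)
Conditions: LiN(iPr)2, THF, −78 °C; Me3SiCl, −78 °C → rt
Reagents that add atoms: chlorotrimethylsilane, C[Si](C)(C)Cl
Why: Kinetic γ-deprotonation of the enoate gives the extended lithium dienolate, which the chlorosilane traps on oxygen (vinylketene acetal formation).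

**Step 2**
Reactants: 4 2,6-dichloro-1,4-benzoquinone; 3 1-methoxy-3-methyl-1-(trimethylsilyloxy)buta-1,3-diene
Product: 7 2-chloro-8-hydroxy-6-methylnaphthalene-1,4-dione (3-chloro-7-methyljuglone), via cycloadduct 5 (not isolated), via silyl ether 6 (not isolated)
Conditions: THF, −30 °C → rt; SiO2, then 1 M HCl/THF, rt
Reagents that add atoms: none
Why: Chlorine-directed Diels–Alder reaction of a vinylketene acetal with a haloquinone, in which the CH2 terminus of 3 bonds to C3 and the acetal carbon to the chlorine-bearing C2, so that loss of HCl and methanol and desilylation leave the hydroxyl peri to the carbonyl that still carries the second chlorine.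

**Step 3**
Reactants: 8 acetyl chloride; 9 1,1-dichloroethene
Product: 11 4,4-dichlorobut-3-en-2-one, via trichloroketone 10 (not isolated)
Conditions: AlCl3, CH2Cl2, 0 °C → rt; ice/HCl; distillation (−HCl)
Reagents that add atoms: none
Why: Friedel–Crafts-type acylation of the alkene at its CH2 end gives the β-trichloro ketone, which eliminates HCl to the conjugated dichloroenone.

**Step 4**
Reactants: 11 4,4-dichlorobut-3-en-2-one
Product: 13 4,4-dimethoxybut-3-en-2-one, via chloromethoxyenone 12 (not isolated)
Conditions: NaOMe (2.2 equiv), MeOH, 0 °C → rt; distillation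
Reagents that add atoms: sodium methoxide, [Na+].[O-]C
Why: Two consecutive addition–elimination (vinylogous acyl substitution) steps replace both β-chlorines of the activated enone by methoxide.

**Step 5**
Reactants: 13 4,4-dimethoxybut-3-en-2-one
Product: 14 1,1-dimethoxy-3-(trimethylsilyloxy)buta-1,3-diene
Conditions: Me3SiCl, Et3N, ZnCl2 (cat.), Et2O, rt → 35 °C
Reagents that add atoms: chlorotrimethylsilane, C[Si](C)(C)Cl
Why: Soft enolisation of the methyl ketone and O-silylation (silyl enol ether formation) give the 2-silyloxydiene without touching the ketene acetal.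

**Step 6**
Reactants: 7 2-chloro-8-hydroxy-6-methylnaphthalene-1,4-dione; 14 1,1-dimethoxy-3-(trimethylsilyloxy)buta-1,3-diene
Product: 17 questin (1,6-dihydroxy-8-methoxy-3-methylanthracene-9,10-dione), via cycloadduct 15 (not isolated), via silyl ether 16 (not isolated)
Conditions: CH2Cl2, rt; then 1 M HCl/THF, rt
Reagents that add atoms: none
Why: Second chlorine-directed Diels–Alder annulation, reinforced by the hydrogen bond from the C8 hydroxyl of 7 to C1=O, in which the acetal carbon of 14 bonds to C2 so that loss of HCl and one methanol leaves OMe at the peri position and, after desilylation, OH at C6.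

**Step 7**
Reactants: 17 questin
Product: 18 1-hydroxy-8-methoxy-3-methyl-6-(pivaloyloxy)anthracene-9,10-dione
Conditions: t-BuCOCl (1.1 equiv), pyridine, CH2Cl2, 0 °C → rt
Reagents that add atoms: pivaloyl chloride, CC(C)(C)C(Cl)=O
Why: Esterification with the bulky acid chloride should occur only at the free C6 phenol, because the C1 hydroxyl is locked in a hydrogen bond to C9=O.

**Step 8**
Reactants: 18 1-hydroxy-8-methoxy-3-methyl-6-(pivaloyloxy)anthracene-9,10-dione
Product: 19 1-(benzyloxy)-8-methoxy-3-methyl-6-(pivaloyloxy)anthracene-9,10-dione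
Conditions: BnBr, K2CO3, KI (cat.), DMF, 60 °C
Reagents that add atoms: benzyl bromide, BrCc1ccccc1
Why: Williamson etherification of the chelated C1 phenoxide under forcing carbonate conditions, which the hindered pivalate should withstand.

**Step 9**
Reactants: 19 1-(benzyloxy)-8-methoxy-3-methyl-6-(pivaloyloxy)anthracene-9,10-dione
Product: 21 1-(benzyloxy)-10-methoxy-3-methyl-8-(pivaloyloxy)dibenzo[b,e]oxepine-6,11-dione, via Criegee adduct 20 (not isolated)
Conditions: CF3CO3H [from (CF3CO)2O, urea·H2O2], Na2HPO4, CH2Cl2, 0 °C → rt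
Reagents that add atoms: trifluoroperacetic acid, OOC(=O)C(F)(F)F
Why: Proposed new method: the peracid adds to the C10 carbonyl to give Criegee adduct 20, and antiperiplanar 1,2-shift of C4a from C10 to the peroxide oxygen with loss of trifluoroacetate forms the C4a–O bond; the closest known reaction type is the Baeyer–Villiger oxidation of benzophenones and of fluorenone to aryl benzoates and dibenzopyranones. The seven-membered lactone arises by ring expansion of the central six-membered ring through insertion of one oxygen, not by a cyclisation, and no stereocentre is formed. Site selectivity (C10, not C9) is expected because C9 is a vinylogous-carbonate-type carbonyl conjugated to O1, O8 and O6 and screened by the two peri ethers, whereas C10 has only peri hydrogens. Migration selectivity (C4a, not C10a) rests on a Hammett argument: C4a carries a meta methyl and a meta benzyloxy group, C10a a meta methoxy and the strongly withdrawing meta pivaloyloxy group. The same ester lowers the electron density of ring A against electrophilic hydroxylation, and the phosphate buffer protects the benzyl ether and the ester.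

**Step 10**
Reactants: 21 1-(benzyloxy)-10-methoxy-3-methyl-8-(pivaloyloxy)dibenzo[b,e]oxepine-6,11-dione
Product: 23 methyl 2-[2-(benzyloxy)-6-hydroxy-4-methylbenzoyl]-5-hydroxy-3-methoxybenzoate, via ring-opened pivalate 22 (not isolated)
Conditions: NaOMe (3 equiv), MeOH/THF, 0 °C → rt; aq. NH4Cl
Reagents that add atoms: sodium methoxide, [Na+].[O-]C
Why: Methoxide transesterification opens the aryl lactone at the former C10 to the ring-A methyl ester and the ring-B phenoxide and then cleaves the aryl pivalate, the benzyl ether being inert.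

**Step 11**
Reactants: 23 methyl 2-[2-(benzyloxy)-6-hydroxy-4-methylbenzoyl]-5-hydroxy-3-methoxybenzoate
Product: 24 methyl 5-(benzyloxy)-2-[2-(benzyloxy)-6-hydroxy-4-methylbenzoyl]-3-methoxybenzoate
Conditions: BnBr (1.05 equiv), K2CO3 (1.1 equiv), acetone, rt → 40 °C
Reagents that add atoms: benzyl bromide, BrCc1ccccc1
Why: Williamson etherification under mild carbonate conditions should alkylate only the acidic, non-chelated ring-A phenol, because the ring-B phenol is hydrogen-bonded to the ketone and flanked by the aroyl group.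

**Step 12**
Reactants: 24 methyl 5-(benzyloxy)-2-[2-(benzyloxy)-6-hydroxy-4-methylbenzoyl]-3-methoxybenzoate
Product: 25 methyl 2-[2-acetoxy-6-(benzyloxy)-4-methylbenzoyl]-5-(benzyloxy)-3-methoxybenzoate
Conditions: Ac2O, pyridine, DMAP (cat.), CH2Cl2, rt
Reagents that add atoms: acetic anhydride, CC(=O)OC(C)=O
Why: DMAP-catalysed acetylation esterifies the only remaining phenol, which is hydrogen-bonded but reachable by the N-acetylpyridinium ion.

**Step 13**
Reactants: 25 methyl 2-[2-acetoxy-6-(benzyloxy)-4-methylbenzoyl]-5-(benzyloxy)-3-methoxybenzoate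
Product: 26 penibenzophenone C (methyl 2-(2-acetoxy-6-hydroxy-4-methylbenzoyl)-5-hydroxy-3-methoxybenzoate)
Conditions: H2 (1 atm), 10% Pd/C, EtOAc, rt
Reagents that add atoms: none
Why: Neutral hydrogenolysis of both aryl benzyl ethers should spare the aryl acetate, the methyl ester and the hindered tetra-ortho-substituted ketone, and the ring-B hydroxyl and acetoxy groups are meta to each other so that acetyl migration is geometrically excluded and would in any case be degenerate.

**Compound list**
1 | methyl 3-methylbut-2-enoate | COC(=O)C=C(C)C | starting material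
2 | lithium 1-methoxy-3-methylbuta-1,3-dien-1-olate (geometry at C1=C2 not controlled) | [Li+].[O-]C(OC)=CC(C)=C | intermediate (not isolated)
3 | 1-methoxy-3-methyl-1-(trimethylsilyloxy)buta-1,3-diene (E/Z mixture at C1=C2, geometry lost on aromatisation) | COC(O[Si](C)(C)C)=CC(C)=C | intermediate
4 | 2,6-dichloro-1,4-benzoquinone | O=C1C=C(Cl)C(=O)C(Cl)=C1 | starting material
5 | 2,8a-dichloro-8-methoxy-6-methyl-8-(trimethylsilyloxy)-4a,5,8,8a-tetrahydronaphthalene-1,4-dione (racemic, cis-fused, both epimers at the ketal carbon) | COC1(O[Si](C)(C)C)C=C(C)C[C@@H]2C(=O)C=C(Cl)C(=O)[C@]12Cl | intermediate (not isolated)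
6 | 2-chloro-6-methyl-8-(trimethylsilyloxy)naphthalene-1,4-dione | O=C1C=C(Cl)C(=O)c2c(O[Si](C)(C)C)cc(C)cc12 | intermediate (not isolated)
7 | 2-chloro-8-hydroxy-6-methylnaphthalene-1,4-dione | O=C1C=C(Cl)C(=O)c2c(O)cc(C)cc12 | intermediate
8 | acetyl chloride | CC(Cl)=O | starting material
9 | 1,1-dichloroethene | C=C(Cl)Cl | starting material
10 | 4,4,4-trichlorobutan-2-one | CC(=O)CC(Cl)(Cl)Cl | intermediate (not isolated)
11 | 4,4-dichlorobut-3-en-2-one | CC(=O)C=C(Cl)Cl | intermediate
12 | 4-chloro-4-methoxybut-3-en-2-one (E/Z mixture) | CC(=O)C=C(Cl)OC | intermediate (not isolated)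
13 | 4,4-dimethoxybut-3-en-2-one | CC(=O)C=C(OC)OC | intermediate
14 | 1,1-dimethoxy-3-(trimethylsilyloxy)buta-1,3-diene | COC(OC)=CC(=C)O[Si](C)(C)C | intermediate
15 | 9a-chloro-8-hydroxy-1,1-dimethoxy-6-methyl-3-(trimethylsilyloxy)-1,4,4a,9a-tetrahydroanthracene-9,10-dione (racemic, cis-fused) | COC1(OC)C=C(O[Si](C)(C)C)C[C@@H]2C(=O)c3cc(C)cc(O)c3C(=O)[C@]12Cl | intermediate (not isolated)
16 | 1-hydroxy-8-methoxy-3-methyl-6-(trimethylsilyloxy)anthracene-9,10-dione | COc1cc(O[Si](C)(C)C)cc2C(=O)c3cc(C)cc(O)c3C(=O)c12 | intermediate (not isolated)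
17 | questin, 1,6-dihydroxy-8-methoxy-3-methylanthracene-9,10-dione | COc1cc(O)cc2C(=O)c3cc(C)cc(O)c3C(=O)c12 | intermediate
18 | 1-hydroxy-8-methoxy-3-methyl-6-(pivaloyloxy)anthracene-9,10-dione | COc1cc(OC(=O)C(C)(C)C)cc2C(=O)c3cc(C)cc(O)c3C(=O)c12 | intermediate
19 | 1-(benzyloxy)-8-methoxy-3-methyl-6-(pivaloyloxy)anthracene-9,10-dione | COc1cc(OC(=O)C(C)(C)C)cc2C(=O)c3cc(C)cc(OCc4ccccc4)c3C(=O)c12 | intermediate
20 | 1-(benzyloxy)-10-hydroxy-8-methoxy-3-methyl-6-(pivaloyloxy)-10-(trifluoroacetylperoxy)anthracen-9(10H)-one (racemic at C10) | COc1cc(OC(=O)C(C)(C)C)cc2C(O)(OOC(=O)C(F)(F)F)c3cc(C)cc(OCc4ccccc4)c3C(=O)c12 | intermediate (not isolated)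
21 | 1-(benzyloxy)-10-methoxy-3-methyl-8-(pivaloyloxy)dibenzo[b,e]oxepine-6,11-dione | COc1cc(OC(=O)C(C)(C)C)cc2C(=O)Oc3cc(C)cc(OCc4ccccc4)c3C(=O)c12 | intermediate
22 | methyl 2-[2-(benzyloxy)-6-hydroxy-4-methylbenzoyl]-3-methoxy-5-(pivaloyloxy)benzoate (present as its sodium phenoxide) | COC(=O)c1cc(OC(=O)C(C)(C)C)cc(OC)c1C(=O)c1c(O)cc(C)cc1OCc1ccccc1 | intermediate (not isolated)
23 | methyl 2-[2-(benzyloxy)-6-hydroxy-4-methylbenzoyl]-5-hydroxy-3-methoxybenzoate | COC(=O)c1cc(O)cc(OC)c1C(=O)c1c(O)cc(C)cc1OCc1ccccc1 | intermediate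
24 | methyl 5-(benzyloxy)-2-[2-(benzyloxy)-6-hydroxy-4-methylbenzoyl]-3-methoxybenzoate | COC(=O)c1cc(OCc2ccccc2)cc(OC)c1C(=O)c1c(O)cc(C)cc1OCc1ccccc1 | intermediate
25 | methyl 2-[2-acetoxy-6-(benzyloxy)-4-methylbenzoyl]-5-(benzyloxy)-3-methoxybenzoate | COC(=O)c1cc(OCc2ccccc2)cc(OC)c1C(=O)c1c(OC(C)=O)cc(C)cc1OCc1ccccc1 | intermediate
26 | penibenzophenone C, methyl 2-(2-acetoxy-6-hydroxy-4-methylbenzoyl)-5-hydroxy-3-methoxybenzoate (no stereocentre) | COC(=O)c1cc(O)cc(OC)c1C(=O)c1c(O)cc(C)cc1OC(C)=O | target

**Total step count:** 13.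
**Longest linear sequence:** 11 steps (8 and 9 → 26 through steps 3–13).

**Steps most likely to fail**

Step 9 (Proposed new method). The peracid may not add to the unreactive quinone carbonyl, may add at C9 instead, or C10a may migrate in place of C4a. The fallback uses known chemistry and sets out from questin 17. The known enzymatic ring cleavage performs the oxygen insertion: incubation with the questin oxygenase system of Aspergillus terreus (cell-free extract or recombinant enzymes, NADPH regenerated with glucose 6-phosphate, air, phosphate buffer pH 7.5, 30 °C) should give desmethylsulochrin F1. Carboxylate alkylation (MeI, NaHCO3, DMF, rt) should then give sulochrin F2. BnBr (2.1 equiv), K2CO3, acetone, 40 °C should benzylate the ring-A phenol and one of the two equivalent ring-B phenols, the last one staying chelated, and this comes back to the route at 24.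

Step 8. Alkylation of the chelated C1 hydroxyl may stall, or the base may strip the pivalate so that O6 is benzylated as well. The fallback sets out from 7 and 14 and moves the benzylation ahead of the second annulation. BnBr, Ag2O, CH2Cl2, rt in the dark should give 8-(benzyloxy)-2-chloro-6-methylnaphthalene-1,4-dione F3. Diels–Alder reaction with 14 (CH2Cl2, rt; then 1 M HCl/THF), now directed by the chlorine alone, should pass through cycloadduct F4 and silyl ether F5 to 1-(benzyloxy)-6-hydroxy-8-methoxy-3-methylanthracene-9,10-dione F6. Pivaloylation of the free C6 phenol (t-BuCOCl, pyridine) comes back to the route at 19.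

Step 11. The two phenols may be discriminated poorly, leading to alkylation of the ring-B hydroxyl or to dialkylation. The fallback sets out from 23 and replaces the alkylation by a bulkier, more discriminating silylation. t-BuMe2SiCl, imidazole, DMF, 0 °C should give methyl 2-[2-(benzyloxy)-6-hydroxy-4-methylbenzoyl]-5-(tert-butyldimethylsilyloxy)-3-methoxybenzoate F7. Ac2O, pyridine, DMAP should give its ring-B acetate F8. Hydrogenolysis (H2, Pd/C, EtOAc) should give methyl 2-(2-acetoxy-6-hydroxy-4-methylbenzoyl)-5-(tert-butyldimethylsilyloxy)-3-methoxybenzoate F9. HF·pyridine, THF, 0 °C should remove the silyl ether without touching the aryl acetate, and this comes back to the route at 26.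

**Further compounds**
F1 | step 9 | desmethylsulochrin, 2-(2,6-dihydroxy-4-methylbenzoyl)-5-hydroxy-3-methoxybenzoic acid | COc1cc(O)cc(C(=O)O)c1C(=O)c1c(O)cc(C)cc1O
F2 | step 9 | sulochrin, methyl 2-(2,6-dihydroxy-4-methylbenzoyl)-5-hydroxy-3-methoxybenzoate | COC(=O)c1cc(O)cc(OC)c1C(=O)c1c(O)cc(C)cc1O
F3 | step 8 | 8-(benzyloxy)-2-chloro-6-methylnaphthalene-1,4-dione | O=C1C=C(Cl)C(=O)c2c(OCc3ccccc3)cc(C)cc12
F4 | step 8 | 8-(benzyloxy)-9a-chloro-1,1-dimethoxy-6-methyl-3-(trimethylsilyloxy)-1,4,4a,9a-tetrahydroanthracene-9,10-dione (racemic, cis-fused) | COC1(OC)C=C(O[Si](C)(C)C)C[C@@H]2C(=O)c3cc(C)cc(OCc4ccccc4)c3C(=O)[C@]12Cl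
F5 | step 8 | 1-(benzyloxy)-8-methoxy-3-methyl-6-(trimethylsilyloxy)anthracene-9,10-dione | COc1cc(O[Si](C)(C)C)cc2C(=O)c3cc(C)cc(OCc4ccccc4)c3C(=O)c12
F6 | step 8 | 1-(benzyloxy)-6-hydroxy-8-methoxy-3-methylanthracene-9,10-dione | COc1cc(O)cc2C(=O)c3cc(C)cc(OCc4ccccc4)c3C(=O)c12
F7 | step 11 | methyl 2-[2-(benzyloxy)-6-hydroxy-4-methylbenzoyl]-5-(tert-butyldimethylsilyloxy)-3-methoxybenzoate | COC(=O)c1cc(O[Si](C)(C)C(C)(C)C)cc(OC)c1C(=O)c1c(O)cc(C)cc1OCc1ccccc1
F8 | step 11 | methyl 2-[2-acetoxy-6-(benzyloxy)-4-methylbenzoyl]-5-(tert-butyldimethylsilyloxy)-3-methoxybenzoate | COC(=O)c1cc(O[Si](C)(C)C(C)(C)C)cc(OC)c1C(=O)c1c(OC(C)=O)cc(C)cc1OCc1ccccc1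
F9 | step 11 | methyl 2-(2-acetoxy-6-hydroxy-4-methylbenzoyl)-5-(tert-butyldimethylsilyloxy)-3-methoxybenzoate | COC(=O)c1cc(O[Si](C)(C)C(C)(C)C)cc(OC)c1C(=O)c1c(OC(C)=O)cc(C)cc1O
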